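Ring B of the naphthazarin core is a quinone whose C2=C3 edge bears nothing but the chiral side chain and sits between the carbonyl carbons C1 and C4. The route therefore cuts C1–C2 and C3–C4: a phthaloylcobalt metallacycle, formed by inserting cobalt into the CO–CO bond of 3,6-dimethoxybenzocyclobutenedione, annulates the terminal alkyne of (S)-6-methylhept-5-en-1-yn-3-yl tiglate, closing ring B at the quinone oxidation level in one operation with the stereocentre and ester already in place. The dione comes from an aryne [2+2] route, the alkyne from an asymmetric ynone reduction; oxidative demethylation of ring A ends the synthesis.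

Key step: step 9

Remark on the chemistry: the carbinol carbon is S in 13, 14, 16, 19, 20 and 21 alike, because the alkynyl or ring carbon outranks the allylic CH2 throughout. The two naphthazarin tautomers (quinone in ring A or in ring B) are assumed to interconvert freely, so 21 is one substance whichever ring emerges as the quinone.

**Route**

Step 1
Reactants: 1 2-bromo-1,4-dimethoxybenzene; 2 1,1-dimethoxyethene
Product: 5 3,6-dimethoxybenzocyclobutenone, via 3,6-dimethoxybenzyne 3 (not isolated), via 1,1,3,6-tetramethoxybenzocyclobutene 4 (not isolated)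
Conditions: NaNH2, THF, reflux; then 1 M HCl, THF–H2O, 25 °C
Reagents that add atoms: water, O
Why: Dehydrobromination of 1 gives the symmetric aryne 3, whose aryne–ketene acetal [2+2] cycloaddition can give only one regioisomer, and mild acetal hydrolysis then unmasks the four-membered ketone.

Step 2
Reactants: 5 3,6-dimethoxybenzocyclobutenone
Product: 6 2,2-dibromo-3,6-dimethoxybenzocyclobutenone
Conditions: NBS (2.2 equiv), (PhCO2)2 (cat.), PhCF3 or CCl4, reflux
Reagents that add atoms: N-bromosuccinimide, O=C1CCC(=O)N1Br
Why: Wohl–Ziegler radical bromination is chosen because the benzylic CH2 next to the carbonyl cannot be oxidised through an enolate (it would be a benzocyclobutadiene), whereas hydrogen abstraction there gives a stabilised radical, so two brominations should raise this carbon to the carbonyl oxidation level.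

Step 3
Reactants: 6 2,2-dibromo-3,6-dimethoxybenzocyclobutenone
Product: 7 3,6-dimethoxybenzocyclobutene-1,2-dione
Conditions: 50% aq H2SO4, 60 °C
Reagents that add atoms: water, O
Why: Gem-dihalide hydrolysis in warm aqueous acid should exchange both benzylic bromides for the carbonyl oxygen, acid being chosen because the strained 1,2-dione tolerates it but is opened by base.

Step 4
Reactants: 8 4-methylpent-3-enoic acid
Product: 9 N-methoxy-N,4-dimethylpent-3-enamide
Conditions: CDI, CH2Cl2, 25 °C; then MeNHOMe·HCl, 25 °C
Reagents that add atoms: N,O-dimethylhydroxylamine hydrochloride, CNOC.Cl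
Why: Amide coupling through the acyl imidazolide proceeds under near-neutral conditions and should give the Weinreb amide without moving the skipped alkene into conjugation.

Step 5
Reactants: 9 N-methoxy-N,4-dimethylpent-3-enamide; 10 trimethylsilylacetylene
Product: 12 6-methyl-1-(trimethylsilyl)hept-5-en-1-yn-3-one, via lithium (trimethylsilyl)acetylide 11 (not isolated)
Conditions: 10, n-BuLi, THF, −78 °C; then 9, −78 → 0 °C; cold aq NH4Cl
Reagents that add atoms: none
Why: In this Weinreb ketone synthesis the acetylide adds once and the chelated tetrahedral adduct persists until the cold quench, so neither over-addition nor conjugation of the β,γ-alkene should intervene.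

Step 6
Reactants: 12 6-methyl-1-(trimethylsilyl)hept-5-en-1-yn-3-one
Product: 13 (S)-6-methyl-1-(trimethylsilyl)hept-5-en-1-yn-3-ol
Conditions: Ru[(S,S)-TsNCHPhCHPhNH](p-cymene) (1 mol %), i-PrOH, 25 °C
Reagents that add atoms: none
Why: Noyori asymmetric transfer hydrogenation of an α,β-acetylenic ketone, in which the (S,S)-TsDPEN catalyst places the alkynyl group where an aryl group sits in aryl ketone reductions and so sets the S carbinol by catalyst control, under base-free conditions that should leave the skipped alkene and the silyl group alone.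

Step 7
Reactants: 13 (S)-6-methyl-1-(trimethylsilyl)hept-5-en-1-yn-3-ol
Product: 14 (S)-6-methylhept-5-en-1-yn-3-ol
Conditions: K2CO3 (0.2 equiv), MeOH, 0 → 25 °C
Reagents that add atoms: none
Why: Base-catalysed protodesilylation cleaves only the alkynyl C–Si bond, so the carbinol C–O bond and its S configuration are untouched.

Step 8
Reactants: 14 (S)-6-methylhept-5-en-1-yn-3-ol; 15 tiglic acid
Product: 16 (S)-6-methylhept-5-en-1-yn-3-yl tiglate
Conditions: DCC, DMAP (cat.), CH2Cl2, 0 → 25 °C
Reagents that add atoms: none
Why: Steglich esterification acylates the alcohol oxygen without breaking the C–O bond, so the S configuration is retained, and tiglic acid, the more stable E acid, should keep its geometry.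

Step 9
Reactants: 7 3,6-dimethoxybenzocyclobutene-1,2-dione; 16 (S)-6-methylhept-5-en-1-yn-3-yl tiglate
Product: 19 alkannin tiglate 5,8-dimethyl ether, via bis(triphenylphosphine) phthaloylcobalt chloride 17 (not isolated), via dimethylglyoxime pyridine phthaloylcobalt chloride 18 (not isolated)
Conditions: 7 (1.2 equiv), ClCo(PPh3)3, PhCl, 25 °C; dimethylglyoxime, pyridine, 25 °C; volatiles removed; then 16, CoCl2·6H2O, ClCH2CH2Cl, 80 °C
Reagents that add atoms: none
Why: Monovalent cobalt of ClCo(PPh3)3 adds oxidatively across the strained CO–CO bond of the four-membered ring of 7 to give the five-membered diacyl complex 17 of trivalent cobalt; exchange of the phosphines for dimethylglyoxime and pyridine gives octahedral 18, in which CoCl2·6H2O labilises a ligand so that alkyne 16 can coordinate, insert into one acyl–cobalt bond and be joined to the second acyl carbon by C–C reductive elimination. The closest known reaction type is the phthaloylcobalt synthesis of naphthoquinones from benzocyclobutenediones and alkynes, which accepts terminal and oxygen-functionalised alkynes. Ring B closes by a formal [4+2] metallacycle annulation, the C1–C8a–C4a–C4 diacyl unit and the alkyne carbons C2 and C3 being stitched together through a seven-membered cobaltacycle, and it arrives as the quinone with no further oxidation. No stereocentre is formed; the S carbinol centre is a spectator because no bond to it is made or broken, and AgBF4, which promotes acyloxy shifts in propargylic esters, is avoided. The selectivity needed is chemoselectivity for the alkyne over the two trisubstituted alkenes, which the substrate secures because only the unhindered terminal alkyne should bind and insert at the crowded cobalt centre; regioselectivity is no issue, since the mirror-symmetric metallacycle gives 19 from either alkyne orientation.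

Step 10
Reactants: 19 alkannin tiglate 5,8-dimethyl ether
Product: 21 alkannin tiglate (target), via alkannin tiglate diquinone 20 (not isolated)
Conditions: AgO (4 equiv), 6 M HNO3, dioxane, 20 °C, 5–10 min; then CHCl3 extract shaken with aq Na2S2O4, 20 °C
Reagents that add atoms: water, O
Why: Oxidative demethylation of the p-dimethoxyarene ring A by AgO (aryl–oxygen cleavage, the new oxygens coming from water) should give diquinone 20, and its two-electron reduction with Na2S2O4 the naphthazarin, so that no Lewis acid or nucleophilic demethylating agent meets the allylic ester and the esterified carbinol cannot cyclise onto the prenyl group.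

**Compound list**

1 | 2-bromo-1,4-dimethoxybenzene | COc1ccc(OC)c(Br)c1 | starting material
2 | 1,1-dimethoxyethene | C=C(OC)OC | starting material
3 | 3,6-dimethoxybenzyne | COC1=CC=C(OC)C#C1 | intermediate (not isolated)
4 | 1,1,3,6-tetramethoxybenzocyclobutene (dimethyl ketal of 5) | COc1ccc(OC)c2c1CC2(OC)OC | intermediate (not isolated)
5 | 3,6-dimethoxybenzocyclobutenone (2,5-dimethoxybicyclo[4.2.0]octa-1,3,5-trien-7-one) | COc1ccc(OC)c2c1CC2=O | intermediate
6 | 2,2-dibromo-3,6-dimethoxybenzocyclobutenone | COc1ccc(OC)c2c1C(Br)(Br)C2=O | intermediate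
7 | 3,6-dimethoxybenzocyclobutene-1,2-dione | COc1ccc(OC)c2c1C(=O)C2=O | intermediate
8 | 4-methylpent-3-enoic acid | CC(C)=CCC(=O)O | starting material
9 | N-methoxy-N,4-dimethylpent-3-enamide | CC(C)=CCC(=O)N(C)OC | intermediate
10 | trimethylsilylacetylene | C[Si](C)(C)C#C | starting material
11 | lithium (trimethylsilyl)acetylide | [Li]C#C[Si](C)(C)C | intermediate (not isolated)
12 | 6-methyl-1-(trimethylsilyl)hept-5-en-1-yn-3-one | CC(C)=CCC(=O)C#C[Si](C)(C)C | intermediate
13 | (S)-6-methyl-1-(trimethylsilyl)hept-5-en-1-yn-3-ol | O[C@@H](CC=C(C)C)C#C[Si](C)(C)C | intermediate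
14 | (S)-6-methylhept-5-en-1-yn-3-ol | O[C@@H](CC=C(C)C)C#C | intermediate
15 | tiglic acid, (E)-2-methylbut-2-enoic acid | C/C=C(\C)C(=O)O | starting material
16 | (S)-6-methylhept-5-en-1-yn-3-yl tiglate | C/C=C(\C)C(=O)O[C@@H](CC=C(C)C)C#C | intermediate
17 | chlorobis(triphenylphosphine)(3,6-dimethoxyphthaloyl)cobalt, five-membered diacyl metallacycle of trivalent cobalt | COc1ccc(OC)c2c1C(=O)[Co-2](Cl)([P+](c1ccccc1)(c1ccccc1)c1ccccc1)([P+](c1ccccc1)(c1ccccc1)c1ccccc1)C2=O | intermediate (not isolated)
18 | chloro(dimethylglyoxime)(pyridine)(3,6-dimethoxyphthaloyl)cobalt, octahedral, dioxime bound through both nitrogens | COc1ccc(OC)c2c1C(=O)[Co-3]1(Cl)([n+]3ccccc3)(C2=O)[N+](O)=C(C)C(C)=[N+]1O | intermediate (not isolated)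
19 | alkannin tiglate 5,8-dimethyl ether, (S)-1-(5,8-dimethoxy-1,4-dioxo-1,4-dihydronaphthalen-2-yl)-4-methylpent-3-en-1-yl tiglate | C/C=C(\C)C(=O)O[C@@H](CC=C(C)C)C1=CC(=O)c2c(OC)ccc(OC)c2C1=O | intermediate
20 | (S)-4-methyl-1-(1,4,5,8-tetraoxo-1,4,5,8-tetrahydronaphthalen-2-yl)pent-3-en-1-yl tiglate | C/C=C(\C)C(=O)O[C@@H](CC=C(C)C)C1=CC(=O)C2=C(C1=O)C(=O)C=CC2=O | intermediate (not isolated)
21 | alkannin tiglate, (S)-1-(5,8-dihydroxy-1,4-dioxo-1,4-dihydronaphthalen-2-yl)-4-methylpent-3-en-1-yl tiglate | C/C=C(\C)C(=O)O[C@@H](CC=C(C)C)C1=CC(=O)c2c(O)ccc(O)c2C1=O | target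

**Step count**

Total step count: 10 (three steps to dione 7, five to alkyne 16, two after convergence).
Longest linear sequence: 7 steps (steps 4–8, then 9 and 10).

**Steps most likely to fail**

Step 9. The low-valent cobalt released after reductive elimination may oligomerise the terminal alkyne, or the Lewis-acid activation may ionise the propargylic ester, so that insertion into the acyl–cobalt bond is outrun. The fallback builds ring B by a Dötz benzannulation instead; it sets out from 1 and 16 and comes back to the route at 19. Bromine–lithium exchange on 1 (n-BuLi, THF, −78 °C) would give 2,5-dimethoxyphenyllithium F1. Its addition to Cr(CO)6 would give lithium pentacarbonyl[(2,5-dimethoxyphenyl)oxidomethylidene]chromate F2, and O-methylation with Me3OBF4 would give pentacarbonyl[(2,5-dimethoxyphenyl)(methoxy)methylidene]chromium F3. Heating F3 with 16 (THF, 55 °C, then air to strip the metal) should assemble ring B from the carbene carbon, the two alkyne carbons and one CO ligand, giving (S)-1-(1-hydroxy-4,5,8-trimethoxynaphthalen-2-yl)-4-methylpent-3-en-1-yl tiglate F4. Oxidation with (NH4)2Ce(NO3)6 in aqueous MeCN at 0 °C would then give 19. Either orientation of the alkyne leads to 19, because the 5,8-dimethoxy-1,4-quinone is symmetric.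

Step 10. The prenyl alkene may be degraded by the acidic oxidising medium, or the very electrophilic diquinone may be captured by water or nitrate before it is reduced. The fallback is a redox relay that oxidises ring A only after ring B has been masked; it sets out from 19 and comes back at 21. Reduction of 19 with Na2S2O4 would give (S)-1-(1,4-dihydroxy-5,8-dimethoxynaphthalen-2-yl)-4-methylpent-3-en-1-yl tiglate F5, and acetylation (Ac2O, pyridine, DMAP) would give (S)-1-(1,4-diacetoxy-5,8-dimethoxynaphthalen-2-yl)-4-methylpent-3-en-1-yl tiglate F6. The dimethoxy ring of F6 is no longer deactivated by a fused quinone, so the milder oxidant (NH4)2Ce(NO3)6 (aqueous MeCN, 0 °C) should demethylate it to (S)-1-(1,4-diacetoxy-5,8-dioxo-5,8-dihydronaphthalen-2-yl)-4-methylpent-3-en-1-yl tiglate F7. The two aryl acetates, far more labile than the hindered conjugated tiglate, would be removed with NH4OAc in aqueous MeOH at 25 °C, and the naphthazarin so formed is 21.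

Step 2. The second bromination at the already brominated benzylic carbon is slow, and forcing it with excess NBS may lead to electrophilic bromination of the electron-rich ring. The fallback needs only one bromination and reaches the dione by nitrate-ester elimination; it sets out from 5 and comes back at 7, bypassing 6 and step 3. NBS (1.0 equiv, radical conditions) would give racemic 2-bromo-3,6-dimethoxybenzocyclobutenone F8. AgNO3 in MeCN would convert it to racemic 3,6-dimethoxy-2-oxobenzocyclobuten-1-yl nitrate F9, and Et3N in CH2Cl2 at 0 °C would eliminate nitrite to give 7.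

**Further compounds**

F1 | step 9 | 2,5-dimethoxyphenyllithium | [Li]c1cc(OC)ccc1OC
F2 | step 9 | lithium pentacarbonyl[(2,5-dimethoxyphenyl)oxidomethylidene]chromate | [Li+].[O-]C(=[Cr](=C=O)(=C=O)(=C=O)(=C=O)=C=O)c1cc(OC)ccc1OC
F3 | step 9 | pentacarbonyl[(2,5-dimethoxyphenyl)(methoxy)methylidene]chromium | COC(=[Cr](=C=O)(=C=O)(=C=O)(=C=O)=C=O)c1cc(OC)ccc1OC
F4 | step 9 | (S)-1-(1-hydroxy-4,5,8-trimethoxynaphthalen-2-yl)-4-methylpent-3-en-1-yl tiglate | C/C=C(\C)C(=O)O[C@@H](CC=C(C)C)c1cc(OC)c2c(OC)ccc(OC)c2c1O
F5 | step 10 | (S)-1-(1,4-dihydroxy-5,8-dimethoxynaphthalen-2-yl)-4-methylpent-3-en-1-yl tiglate | C/C=C(\C)C(=O)O[C@@H](CC=C(C)C)c1cc(O)c2c(OC)ccc(OC)c2c1O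
F6 | step 10 | (S)-1-(1,4-diacetoxy-5,8-dimethoxynaphthalen-2-yl)-4-methylpent-3-en-1-yl tiglate | C/C=C(\C)C(=O)O[C@@H](CC=C(C)C)c1cc(OC(C)=O)c2c(OC)ccc(OC)c2c1OC(C)=O
F7 | step 10 | (S)-1-(1,4-diacetoxy-5,8-dioxo-5,8-dihydronaphthalen-2-yl)-4-methylpent-3-en-1-yl tiglate | C/C=C(\C)C(=O)O[C@@H](CC=C(C)C)c1cc(OC(C)=O)c2C(=O)C=CC(=O)c2c1OC(C)=O
F8 | step 2 | 2-bromo-3,6-dimethoxybenzocyclobutenone (racemic) | COc1ccc(OC)c2c1C(Br)C2=O
F9 | step 2 | 3,6-dimethoxy-2-oxobenzocyclobuten-1-yl nitrate (racemic) | COc1ccc(OC)c2c1C(O[N+](=O)[O-])C2=O
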